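I decide to carry one number through these flasks, and to get it twice before I believe it.

| flask | substrate | partner | remark | time |
|---|---|---|---|---|
| gamma | 0.050 M | 0.055 M | run made earlier |  |
| theta | 0.050 M | 0.028 M | run made earlier |  |
| epsilon | 0.050 M | 0.11 M | run made earlier |  |
| Sunday's | 0.050 M | 0.0550 M (fed, over 40.0 min) | all but partner at the start; partner goes in evenly over 40.0 min, the run ends at 80 min | 80 min |
| Friday's | 0.050 M | 0.0550 M | a closed flask charged with all of it at once and left for 80 min | 80 min |
| Wednesday's | 0.050 M (fed, over 40.0 min) | 0.0550 M | all but substrate at the start; substrate goes in evenly over 40.0 min, the run ends at 80 min | 80 min |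
| Saturday's | 0.050 M | 0.0550 M | a single well-mixed tank run continuously and read at steady state, 80 min in it on average |  |

- gamma (time / min: target / %, substrate / %): 8.00: 5, 91; 20.0: 13, 79; 40.0: 24, 58; 60.0: 32, 45; 80.0: 40, 38
- theta (time / min: target / %, substrate / %): 4.00: 6, 97; 12.0: 9, 90; 20.0: 10, 81; 30.0: 17, 74; 50.0: 31, 59
- epsilon (time / min: target / %, substrate / %): 4.00: 4, 92; 12.0: 8, 79; 20.0: 16, 71; 30.0: 19, 55; 50.0: 26, 39

(readings scatter by 1.5 percentage points)

- the set-up with the highest amount of target at the outlet or at the end, in percent of the substrate put in ("none" if the first two lie within 2 percentage points) (Sunday's / Friday's / Wednesday's / Saturday's / none)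
- amount of target at the outlet or at the end, in percent of the substrate put in, Sunday's
- amount of target at the outlet or at the end, in percent of the substrate put in, Friday's
- amount of target at the outlet or at the end, in percent of the substrate put in, Wednesday's
- amount of target at the outlet or at the end, in percent of the substrate put in, Saturday's

- the stated concentrations are those of everything mixed, before any reaction; amounts are the same in each set-up
- what was read earlier has a scatter of 1.5 percentage points, one standard deviation
- the feed brings no volume worth counting
- the earlier runs were made in a closed, stirred flask

In logarithms, substrate gives each run a loss rate. Read from its last point, the theta run shows 0.0106 /min, the epsilon run 0.0188 /min. The rise with partner, 0.101 /M/min, I read as a pseudo-first-order side loss, and extending the line to zero partner leaves 0.00773 /min.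

The second way uses a target reading from the gamma run: its share of the substrate lost, 64.5 %, times that run's loss rate gives 0.00780 /min. The first way touches no target reading, yet the two agree, so I trust the number.

I call it the target clock, k_T, the fraction of the substrate present that becomes target each minute. Target is then k_T times the area under the substrate curve.

I reckon that area with the partner fed so far taken as undiminished, so full partner gives a total loss rate of 0.0133 /min, and over Sunday's feed I use the mean of the loss rate. My figures are 41.4 % for Sunday's, 38.5 % for Friday's, 32.0 % for Wednesday's and 30.3 % for Saturday's. In these figures Sunday's stands highest, ahead of Friday's by 2.9 percentage points against a margin of 2 points.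

The forecast, made separately, names Sunday's, with 42 %, 39 %, 32 % and 31 % in the same order, on the ground that “Sunday's slow partner feed keeps partner low early”. Its order matches mine; its figures for Sunday's, Friday's and Saturday's stand 0.60 points, 0.50 points and 0.70 points above mine.

The flask gives Sunday's as best, with 42.1 %, 39.1 %, 32.3 % and 31.6 % in the same order.

    substrate + partner ⇌ intermediate A (K = 140 /M, k = 0.102 /M/min)
    substrate → target (k = 0.00780 /min)
    partner + intermediate A → side product A (k = 0.188 /M/min)
    intermediate A ⇌ intermediate B (K = 1.30, k = 0.00884 /min)
    substrate + intermediate A → side product B (k = 0.0134 /M/min)

In Sunday's, substrate goes from 65.9 % at 40.0 min to 39.9 % at 80.0 min. The clock times the logarithmic mean of those amounts, over that interval, adds 16 points to the 25.9 % of target, against 42.1 % in the flask. Left until 5.0 h, the same flask falls to 3.52 % substrate, and the same reckoning from 42.1 % gives 67.8 %. That flask holds 66.9 % target.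

The data are simulated with constants of no real substance, noise included.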